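**Small charge.** The initiator in delta is a small charge, 2.50 mM against 0.25 M of free monomer, so the chain length asked for is a matter of counting turnovers. Delta gives 95.0 for the free monomer spared by the protic impurity per initiator charged, the turnover count, in the trade the target degree of polymerisation. Theta, with its larger loading, gives 23.8.

| setting | teal | red | delta | theta |
|---|---|---|---|---|
| free monomer | 0.25 M (fed, over 2.0 min) | 0.25 M (fed, over 2.0 min) | 0.25 M (fed, over 2.0 min) | 0.25 M (fed, over 2.0 min) |
| transfer agent | 2.5 mM | 2.5 mM | 2.50 mM | 2.50 mM |
| protic impurity | 0.0125 M | 0.0125 M | 0.0125 M | 0.0125 M |
| initiator | 1.1 mol% | 6.1 mol% | 1 mol% | 4 mol% |
| remark | run made earlier; the fed solution adds 0.20 times the starting volume | run made earlier; the fed solution adds 0.20 times the starting volume | the fed solution adds 0.20 times the starting volume | the fed solution adds 0.20 times the starting volume |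
| time |  |  | 5.0 h | 5.0 h |

| run | time / h | monomer in chains / % | free monomer / % |
|---|---|---|---|
| teal | 0.250 | 37 | 61 |
| teal | 0.667 | 63 | 33 |
| teal | 1.50 | 80 | 16 |
| teal | 4.00 | 89 | 5 |
| red | 0.250 | 89 | 7 |
| red | 0.667 | 96 | 2 |
| red | 1.50 | 94 | 1 |
| red | 4.00 | 94 | 3 |

(scatter of a reading: 1.5 percentage points)

- charges are per starting volume, the dose included; the dosed solution carries all of it
- the average divides the monomer in chains by the number of chains begun, living and dead together
- steps thought possible: protic impurity + free monomer -> quenched substrate; living end + transfer agent -> dead chain; free monomer + initiator -> living end + monomer in chains; free monomer + living end -> monomer in chains + living end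
- the earlier runs do not show the number of chains; that part of a forecast is a guess

1. which of the two ends with the longer chains by the average number of monomer units in a chain (chains begun, living or dead) ("neither" if they lie within 10%) (delta / theta / neither)
2. average number of monomer units in a chain (chains begun, living or dead) at the end, delta
3. average number of monomer units in a chain (chains begun, living or dead) at the end, theta

**Two ways.** The spared share can be had twice. From the charges, the protic impurity can quench 5.00% of the free monomer. From the readings at 4.00 h, chains plus free monomer fall short of the charge by 4.50% on average over teal and red, each reading scattering by 1.5 percentage points. These are different sources and they agree, so the spared share is trusted.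

**Where they part.** Lengths can also be had twice, as the count or as monomer in chains at 4.00 h per initiator charged. In the red run they lie together, 15.6 and 15.4. In the teal run they part, 86.4 and 80.9, and free monomer still stands there at 5%. So in the teal run the count cheats, for it supposes the free monomer finished. Neither way sees the chains begun, but these are bounded by the initiator charged. Theta's count is therefore a floor once its free monomer is used, and the red run, with more initiator than theta, read 7% free at 0.250 h. Taking delta's initiator as all begun, which is a guess, this reckoning puts delta below 95.0 and theta at or above 23.8, and its judgement is that delta ends the longer.

**Result.** The forecast chose delta, with 91 (75 to 105) for delta and 23.7 (21 to 28) for theta, noting “Chain count assumes all initiator starts chains”. The simulation also gives delta, at 82.6 against 27.3. Delta lies under its count of 95.0 with 12% of the free monomer left, and theta lies above its count of 23.8 with 13% of the initiator left.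

    protic impurity + free monomer → quenched substrate (k = 0.580 /M/s)
    living end + transfer agent → dead chain (kL = 0.930 /M/s)
    free monomer + initiator → living end + monomer in chains (k = 0.0210 /M/s)
    free monomer + living end → monomer in chains + living end, rate k4*[living end]*[free monomer] (k = 0.530 /M/s)

**Same count.** In delta at 0.354 h, the living end has a half-life of 0.27 h against the transfer agent, shorter than the 0.50 h of free monomer going into chains. At 5.00 h, delta holds 12.4% free monomer beside 82.6% in chains. The neighbour of delta with 0.050 M of protic impurity has a count of 80.0. The computed length there is 69.5, with 10.5% of the free monomer left.

The earlier runs and the new flask were computed from invented constants, and the scatter is random.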